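**Plan**

1. Retrosynthesis: ring C is opened at O1–C2 (phenol plus formyl group, the reverse of hemiacetal formation and dehydration). The C3–C4 bond is then undone as a 1,2-aroyl shift, which leads back to a trans-chalcone epoxide. Removing the epoxide oxygen and cutting the chalcone Cα=Cβ bond (the later C2–C3 bond) leaves a ring-A acetophenone and a ring-B aldehyde.
2. Enabling feature: C3 of ring C is bonded to both the carbonyl carbon C4 and ring B. The 2'- and 4'-methoxy groups of ring B can take up positive charge at the carbon that carries this ring, so an epoxide ionised there draws the aroyl group over from the adjacent carbon.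
3. Forward: rings A and B are purchased. The chain is joined by Claisen–Schmidt condensation (C2–C3), oxidised to the epoxide and rearranged with BF3·OEt2 (C3–C4 formed, no ring closed). Ring C closes last at O1–C2 when acid frees the phenol.
4. Stereochemistry: the target has no stereocentre. The (E)-alkene and the racemic trans-epoxide are transient, both epoxide centres vanish in the shift, and the (Z)-enol geometry after the shift is set by its internal hydrogen bond.

Key step: step 4

Remark: isoflavone numbering (O1, C2, C3, C4; primed numbers for ring B) is used for the skeleton; epoxide 7 is a racemate with one enantiomer drawn; compounds 1, 2 and 4 are taken as purchased.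

**Route**

Step 1
Reactants: 1 1-(2-hydroxy-4,5-dimethoxyphenyl)ethan-1-one; 2 chloromethyl methyl ether
Product: 3 1-[4,5-dimethoxy-2-(methoxymethoxy)phenyl]ethan-1-one
Conditions: NaH (1.1 equiv), DMF, 0 °C; then MOMCl, 0 °C → rt
Reagents that add atoms: chloromethyl methyl ether (compound 2), COCCl
Why: Methoxymethyl ether formation by SN2 O-alkylation of the sodium phenoxide (Williamson type) with the very reactive α-chloro ether; NaH breaks the phenol–carbonyl hydrogen bond and deprotonates the phenol long before the methyl ketone, so C-alkylation is not expected.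

Step 2
Reactants: 3 1-[4,5-dimethoxy-2-(methoxymethoxy)phenyl]ethan-1-one; 4 2,3,4-trimethoxybenzaldehyde
Product: 6 (E)-1-[4,5-dimethoxy-2-(methoxymethoxy)phenyl]-3-(2,3,4-trimethoxyphenyl)prop-2-en-1-one, via aldol adduct 5 (not isolated)
Conditions: KOH (aq.), EtOH, rt
Reagents that add atoms: none
Why: Claisen–Schmidt (crossed aldol) condensation: only the ketone can enolise, the aldol 5 loses water by E1cB and the conjugated enone forms as the thermodynamically preferred E isomer, while the base-stable MOM ether keeps the phenol from closing to a flavanone.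

Step 3
Reactants: 6 (E)-1-[4,5-dimethoxy-2-(methoxymethoxy)phenyl]-3-(2,3,4-trimethoxyphenyl)prop-2-en-1-one
Product: 7 rac-[4,5-dimethoxy-2-(methoxymethoxy)phenyl][(2S,3R)-3-(2,3,4-trimethoxyphenyl)oxiran-2-yl]methanone (racemic trans-epoxide)
Conditions: 30% aq. H2O2, NaOH, MeOH/THF, 0 °C → rt; neutral work-up, used crude
Reagents that add atoms: hydrogen peroxide, OO
Why: Weitz–Scheffer nucleophilic epoxidation: hydroperoxide adds to the β-carbon and the enolate displaces hydroxide from the peroxide oxygen; free rotation before closure places aroyl and aryl trans, which sets the two new stereocentres relative to each other only (racemate), and with the phenol masked the Algar–Flynn–Oyamada cyclisation cannot intervene.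

Step 4
Reactants: 7 rac-[4,5-dimethoxy-2-(methoxymethoxy)phenyl][(2S,3R)-3-(2,3,4-trimethoxyphenyl)oxiran-2-yl]methanone
Product: 9 (Z)-3-hydroxy-1-[4,5-dimethoxy-2-(methoxymethoxy)phenyl]-2-(2,3,4-trimethoxyphenyl)prop-2-en-1-one, via ketoaldehyde tautomer 8 (not isolated)
Conditions: BF3·OEt2 (0.5 equiv), CH2Cl2, −40 → 0 °C; cold pH 7 phosphate buffer
Reagents that add atoms: none
Why: BF3 binds the oxirane oxygen and the C–O bond at the carbon carrying ring B heterolyses, because the benzylic cation is delocalised onto the ortho- and para-methoxy groups of that ring while the other oxirane carbon is deactivated by the adjacent carbonyl. The aroyl group then moves with its bonding pair from the neighbouring carbon to the cationic centre, the carbon left behind becomes the formyl group of ketoaldehyde 8, and 8 tautomerises to the hydrogen-bonded (Z)-enol 9. The closest known reaction type is exactly this Lewis-acid (Meinwald-type, semipinacol) rearrangement of chalcone epoxides to 2-aryl-3-oxopropanals by 1,2-acyl shift. No ring is closed and no stereocentre is kept: both oxirane centres are destroyed, the labile centre of 8 disappears on enolisation, and the enol geometry is dictated by the O–H···O=C chelate. The step needs ionisation at the benzylic rather than the α-keto carbon and migration of acyl rather than hydride (which would give a 1,2-diketone); the donor-rich ring B secures the first and the well-established preference of an acyl group to migrate to a stabilised benzylic cation secures the second. A substoichiometric charge of BF3·OEt2 at low temperature should spare the aryl MOM acetal, since the donor-activated oxirane opens much faster than the acetal is attacked.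

Step 5
Reactants: 9 (Z)-3-hydroxy-1-[4,5-dimethoxy-2-(methoxymethoxy)phenyl]-2-(2,3,4-trimethoxyphenyl)prop-2-en-1-one
Product: 12 6,7-dimethoxy-3-(2,3,4-trimethoxyphenyl)-4H-chromen-4-one (6,7,2',3',4'-pentamethoxyisoflavone), via free phenol enol 10 (not isolated), via 2-hydroxyisoflavanone 11 (not isolated)
Conditions: HCl (ca. 2 M in MeOH), 60 °C
Reagents that add atoms: none
Why: Acid-catalysed transacetalisation hands the MOM group to methanol, the freed phenol of 10 adds to the formyl carbon (6-exo-trig hemiacetal formation) and the 2-hydroxyisoflavanone 11 is dehydrated under the same acid to the aromatic 4-pyranone, which is the standard closure of 2-formyldeoxybenzoins to isoflavones.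

**Compound list**

```
1 | 1-(2-hydroxy-4,5-dimethoxyphenyl)ethan-1-one | CC(=O)c1cc(OC)c(OC)cc1O | starting material
2 | chloromethyl methyl ether (MOMCl) | COCCl | starting material
3 | 1-[4,5-dimethoxy-2-(methoxymethoxy)phenyl]ethan-1-one | CC(=O)c1cc(OC)c(OC)cc1OCOC | intermediate
4 | 2,3,4-trimethoxybenzaldehyde | COc1ccc(C=O)c(OC)c1OC | starting material
5 | 3-hydroxy-1-[4,5-dimethoxy-2-(methoxymethoxy)phenyl]-3-(2,3,4-trimethoxyphenyl)propan-1-one (aldol adduct; racemic, carbinol centre left undefined) | COCOc1cc(OC)c(OC)cc1C(=O)CC(O)c1ccc(OC)c(OC)c1OC | intermediate (not isolated)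
6 | (E)-1-[4,5-dimethoxy-2-(methoxymethoxy)phenyl]-3-(2,3,4-trimethoxyphenyl)prop-2-en-1-one | COCOc1cc(OC)c(OC)cc1C(=O)/C=C/c1ccc(OC)c(OC)c1OC | intermediate
7 | rac-[4,5-dimethoxy-2-(methoxymethoxy)phenyl][(2S,3R)-3-(2,3,4-trimethoxyphenyl)oxiran-2-yl]methanone (trans-epoxide; racemate, one enantiomer drawn) | COCOc1cc(OC)c(OC)cc1C(=O)[C@H]1O[C@@H]1c1ccc(OC)c(OC)c1OC | intermediate
8 | 3-[4,5-dimethoxy-2-(methoxymethoxy)phenyl]-3-oxo-2-(2,3,4-trimethoxyphenyl)propanal (ketoaldehyde tautomer; racemic, labile centre left undefined) | COCOc1cc(OC)c(OC)cc1C(=O)C(C=O)c1ccc(OC)c(OC)c1OC | intermediate (not isolated)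
9 | (Z)-3-hydroxy-1-[4,5-dimethoxy-2-(methoxymethoxy)phenyl]-2-(2,3,4-trimethoxyphenyl)prop-2-en-1-one (chelated enol) | COCOc1cc(OC)c(OC)cc1C(=O)/C(=C\O)c1ccc(OC)c(OC)c1OC | intermediate
10 | (Z)-3-hydroxy-1-(2-hydroxy-4,5-dimethoxyphenyl)-2-(2,3,4-trimethoxyphenyl)prop-2-en-1-one | COc1cc(O)c(cc1OC)C(=O)/C(=C\O)c1ccc(OC)c(OC)c1OC | intermediate (not isolated)
11 | 2-hydroxy-6,7-dimethoxy-3-(2,3,4-trimethoxyphenyl)-2,3-dihydro-4H-chromen-4-one (mixture of stereoisomers, centres left undefined) | COc1cc2OC(O)C(c3ccc(OC)c(OC)c3OC)C(=O)c2cc1OC | intermediate (not isolated)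
12 | 6,7-dimethoxy-3-(2,3,4-trimethoxyphenyl)-4H-chromen-4-one (6,7,2',3',4'-pentamethoxyisoflavone) | COc1cc2occ(-c3ccc(OC)c(OC)c3OC)c(=O)c2cc1OC | target
```

**Step count**

Total steps: 5. Longest linear sequence: 5 steps (1 → 3 → 6 → 7 → 9 → 12).

**Steps most likely to fail**

Step 4. The danger is Lewis-acid cleavage of the MOM acetal before the shift, after which the free phenol rather than the aroyl group would capture the benzylic cation and close a 3-hydroxyflavanone. Fluoride capture of the long-lived cation and loss of the formyl carbon during work-up are further risks. The fallback sets out from chalcone 6 and comes back to the route at 12. It reaches the same branched chain by oxidative 1,2-aryl migration of the chalcone, a different and well-known reaction. Treatment of 6 with Tl(NO3)3·3H2O in MeOH/HC(OMe)3 at rt should move ring B from Cβ to Cα, trivalent thallium adding to the alkene and leaving as monovalent thallium. This would give the acetal 3,3-dimethoxy-1-[4,5-dimethoxy-2-(methoxymethoxy)phenyl]-2-(2,3,4-trimethoxyphenyl)propan-1-one F1. HCl in MeOH at 60 °C should then remove the MOM group and close ring C with loss of methanol to give 12.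

Step 3. Conjugate addition of hydroperoxide may be slow because the donor-rich ring B deactivates the β-carbon, which gives retro-aldol cleavage in the alkaline medium time to compete. The epoxide is also prone to acid-triggered opening during isolation, hence the neutral work-up and use of crude material. The fallback sets out from 3 (with aldehyde 4) and comes back at 7, building the epoxide by Darzens condensation instead of oxidising the alkene. Ketone 3 with LiN(SiMe3)2 and Me3SiCl in THF at −78 °C should give the silyl enol ether {1-[4,5-dimethoxy-2-(methoxymethoxy)phenyl]ethenyl}oxy(trimethyl)silane F2. NBS in THF at 0 °C should convert it under non-acidic conditions into 2-bromo-1-[4,5-dimethoxy-2-(methoxymethoxy)phenyl]ethan-1-one F3. F3 and aldehyde 4 with NaOMe in MeOH/THF at 0 °C should then give 7, since the reversible aldol step followed by intramolecular displacement of bromide favours the trans-epoxide.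

Step 5. Retro-Claisen methanolysis of the β-ketoaldehyde may outpace ring closure, or the reaction may stall at the cyclic hemiacetal stage. The fallback sets out from 9 and comes back at 12. It drives the deformylation to completion on purpose (HCl/MeOH, reflux) to give the deoxybenzoin 1-(2-hydroxy-4,5-dimethoxyphenyl)-2-(2,3,4-trimethoxyphenyl)ethan-1-one F4. C2 is then re-installed with Me2NCH(OMe)2 in toluene at 100 °C. Condensation at the doubly activated methylene should give the enaminone 3-(dimethylamino)-1-(2-hydroxy-4,5-dimethoxyphenyl)-2-(2,3,4-trimethoxyphenyl)prop-2-en-1-one F5, whose phenol adds to the enamine carbon and expels dimethylamine to give 12.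

**Further compounds**

```
F1 | step 4 | 3,3-dimethoxy-1-[4,5-dimethoxy-2-(methoxymethoxy)phenyl]-2-(2,3,4-trimethoxyphenyl)propan-1-one (racemic, centre left undefined) | COCOc1cc(OC)c(OC)cc1C(=O)C(C(OC)OC)c1ccc(OC)c(OC)c1OC
F2 | step 3 | {1-[4,5-dimethoxy-2-(methoxymethoxy)phenyl]ethenyl}oxy(trimethyl)silane | C=C(O[Si](C)(C)C)c1cc(OC)c(OC)cc1OCOC
F3 | step 3 | 2-bromo-1-[4,5-dimethoxy-2-(methoxymethoxy)phenyl]ethan-1-one | BrCC(=O)c1cc(OC)c(OC)cc1OCOC
F4 | step 5 | 1-(2-hydroxy-4,5-dimethoxyphenyl)-2-(2,3,4-trimethoxyphenyl)ethan-1-one | COc1cc(O)c(cc1OC)C(=O)Cc1ccc(OC)c(OC)c1OC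
F5 | step 5 | 3-(dimethylamino)-1-(2-hydroxy-4,5-dimethoxyphenyl)-2-(2,3,4-trimethoxyphenyl)prop-2-en-1-one (push-pull alkene, geometry not fixed; not isolated) | COc1cc(O)c(cc1OC)C(=O)C(=CN(C)C)c1ccc(OC)c(OC)c1OC
```
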